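**Strategy**

1. Retrosynthesis: the ester arm is cut at the cinnamate Cα=Cβ bond (Z-selective olefination) and at the O19–acyl bond, the diene at C13–C14 (cross-coupling of a C13 enol triflate), ring B at C9–C10, ring A at C4–C5, and the open chain at C1–C2 into a geranylacetone-derived allylic bromide and an 8-phenylmenthyl 2-methylacetoacetate.
2. Forward order: C1–C2 is joined by dianion alkylation; one Mn(OAc)3/Cu(OAc)2 radical cascade (trivalent manganese, divalent copper) closes ring A and then ring B; C3 is deoxygenated and C19 reduced; the vinyl unit C14–C15 is coupled to C13; the (Z)-p-coumarate is built on O19 last.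
3. Enabling feature: rings A and B form a trans-decalin whose contiguous stereocentres C4 (quaternary; C18 equatorial, oxygenated C19 axial and cis to C20), C5, C10 and C9 end at the exocyclic C8=C17 methylene. This is the imprint of a C4 keto ester radical running 6-endo/6-endo over the C5=C10 and C8=C9 E-alkenes and being terminated at C8 by copper.
4. Stereochemistry: C4, C5, C9 and C10 all arise in the cascade. Relative configuration comes from the chair–chair transition state of the E,E-diene (alkene geometry from geranylacetone and the E-selective SeO2 oxidation), absolute configuration from the (1S,2R,5S)-8-phenylmenthyl ester; the Z-alkene comes from the bis(trifluoroethyl)phosphonate olefination.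

Key step: step 6

Assumption: without a chelating metal, the (1S,2R,5S)-8-phenylmenthyl ester is taken to expose the face of the C4 radical that leads to the ent-labdane series (mirror image of the sense expected for the (1R,2S,5R) ester in the normal series). The absolute configuration is to be secured on the product of step 6 before material is carried on; should the sense prove opposite, the (1R,2S,5R) alcohol replaces its antipode with no other change.

Labdane numbering is used throughout; the target is (4R,5S,9R,10S).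

**Route**

Step 1
Reactants: 1 (E)-geranylacetone
Product: 2 2-[(3E)-4,8-dimethylnona-3,7-dien-1-yl]-2-methyl-1,3-dioxolane
Conditions: ethylene glycol, PPTS (cat.), benzene, reflux, Dean–Stark trap
Reagents that add atoms: ethylene glycol, OCCO
Why: Acid-catalysed ketalization with azeotropic removal of water masks the methyl ketone for the later carbanion chemistry, PPTS being mild enough to leave both trisubstituted alkenes and the E geometry untouched.

Step 2
Reactants: 2 2-[(3E)-4,8-dimethylnona-3,7-dien-1-yl]-2-methyl-1,3-dioxolane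
Product: 3 (2E,6E)-2,6-dimethyl-9-(2-methyl-1,3-dioxolan-2-yl)nona-2,6-dien-1-ol
Conditions: SeO2 (0.1 equiv), t-BuOOH (in decane, 2.5 equiv), salicylic acid (0.1 equiv), CH2Cl2, 0 °C to rt
Reagents that add atoms: selenium dioxide (relays the oxygen), O=[Se]=O; tert-butyl hydroperoxide (stoichiometric oxygen source), CC(C)(C)OO
Why: The catalytic Riley allylic oxidation (ene reaction followed by a [2,3]-sigmatropic shift) attacks the E-methyl group of the terminal, most electron-rich and least hindered alkene, so the (E)-allylic alcohol should result while the non-aqueous medium spares the dioxolane.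

Step 3
Reactants: 3 (2E,6E)-2,6-dimethyl-9-(2-methyl-1,3-dioxolan-2-yl)nona-2,6-dien-1-ol
Product: 5 2-[(3E,7E)-9-bromo-4,8-dimethylnona-3,7-dien-1-yl]-2-methyl-1,3-dioxolane, via allylic mesylate 4 (not isolated)
Conditions: MsCl, Et3N, THF, −40 °C; then LiBr, THF, 0 °C
Reagents that add atoms: lithium bromide, [Li+].[Br-]
Why: Mesylation followed by SN2 displacement with bromide converts a primary allylic alcohol into the bromide without allylic transposition or loss of alkene geometry, under conditions the ketal tolerates.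

Step 4
Reactants: 6 (1S,2R,5S)-8-phenylmenthol; 7 ethyl 2-methyl-3-oxobutanoate
Product: 8 (1S,2R,5S)-8-phenylmenthyl 2-methyl-3-oxobutanoate
Conditions: DMAP (0.3 equiv), toluene, reflux, ethanol distilled off
Reagents that add atoms: none
Why: DMAP-catalysed transesterification of a β-keto ester (through the acylketene) should proceed with the hindered secondary alcohol once ethanol is removed; C2 of the keto ester remains a mixture, which is irrelevant because it becomes the radical centre.

Step 5
Reactants: 8 (1S,2R,5S)-8-phenylmenthyl 2-methyl-3-oxobutanoate; 5 2-[(3E,7E)-9-bromo-4,8-dimethylnona-3,7-dien-1-yl]-2-methyl-1,3-dioxolane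
Product: 10 (1S,2R,5S)-8-phenylmenthyl (6E,10E)-2,6,10-trimethyl-13-(2-methyl-1,3-dioxolan-2-yl)-3-oxotrideca-6,10-dienoate, via sodium lithium dienolate 9 (not isolated)
Conditions: NaH (1.1 equiv), THF, 0 °C; n-BuLi (1.05 equiv), 0 °C; then 5, 0 °C to rt
Reagents that add atoms: none
Why: In this β-keto ester dianion alkylation the more reactive terminal carbanion displaces the primary allylic bromide by SN2, forming C1–C2 with both E-alkenes intact and the hindered ester untouched.

Step 6
Reactants: 10 (1S,2R,5S)-8-phenylmenthyl (6E,10E)-2,6,10-trimethyl-13-(2-methyl-1,3-dioxolan-2-yl)-3-oxotrideca-6,10-dienoate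
Product: 11 (1S,2R,5S)-8-phenylmenthyl (4S,5S,9R,10S)-13,13-ethylenedioxy-3-oxo-14,15-dinorlabd-8(17)-en-19-oate
Conditions: Mn(OAc)3 (anhydrous, 2.2 equiv), Cu(OAc)2 (anhydrous, 1.0 equiv, regenerated in the cycle), KOAc (2 equiv), degassed glacial AcOH, 20 °C; chromatography to remove minor isomers
Reagents that add atoms: none
Why: Mn(OAc)3 (trivalent manganese) oxidises the enol of the α-methyl β-keto ester to the C4 radical, this adds to C5 and the resulting C10 radical adds to C9, and Cu(OAc)2 (divalent copper) captures the C8 radical as an alkylcopper species (trivalent copper) that loses a C17 hydrogen by β-hydride elimination, the monovalent copper being re-oxidised by Mn(OAc)3. The closest known reaction type is the Mn(OAc)3/Cu(OAc)2 oxidative free-radical polyene cyclization of α-alkyl β-keto esters to trans-decalins, including its 8-phenylmenthyl ester-controlled form. Ring A closes by 6-endo-trig attack of C4 on the C5=C10 alkene (bond C4–C5) and ring B by 6-endo-trig attack of C10 on the C8=C9 alkene (bond C9–C10). C5, C10 and C9 are set by the chair–chair transition state of the E,E-diene (trans fusion, C11 equatorial), C4 by the dipole-opposed geometry of the keto ester radical that places the ester axial and cis to C20, and the absolute sense of all four by the phenyl group of the auxiliary, which blocks one face of the C4 radical. The step needs endo rather than exo closure, a single oxidation and an exocyclic terminus: the methyl groups on C10 and C8 steer attack to the unsubstituted alkene carbons and give tertiary radicals, the α-methyl group leaves no hydrogen at C4 for over-oxidation, and the copper elimination takes the most accessible hydrogen (C17). The dioxolane at C13 offers no radical acceptor and is kept intact by the anhydrous, acetate-buffered medium.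

Step 7
Reactants: 11 (1S,2R,5S)-8-phenylmenthyl (4S,5S,9R,10S)-13,13-ethylenedioxy-3-oxo-14,15-dinorlabd-8(17)-en-19-oate
Product: 12 (4R,5S,9R,10S)-13,13-ethylenedioxy-14,15-dinorlabd-8(17)-ene-3,19-diol
Conditions: LiAlH4 (4 equiv), THF, 0 °C to reflux; aqueous NaOH work-up; auxiliary 6 recovered by chromatography
Reagents that add atoms: none
Why: Hydride reduction with LiAlH4 should take the C3 ketone to the carbinol (equatorial alcohol expected, configuration immaterial) and the hindered C19 ester to the primary alcohol with release of the auxiliary, while ketal and isolated alkene are inert.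

Step 8
Reactants: 12 (4R,5S,9R,10S)-13,13-ethylenedioxy-14,15-dinorlabd-8(17)-ene-3,19-diol
Product: 13 (4R,5S,9R,10S)-19-(tert-butyldiphenylsilyloxy)-13,13-ethylenedioxy-14,15-dinorlabd-8(17)-en-3-ol
Conditions: TBDPSCl (1.1 equiv), imidazole, DMF, 0 °C to rt
Reagents that add atoms: tert-butyl(chloro)diphenylsilane, CC(C)(C)[Si](Cl)(c1ccccc1)c1ccccc1
Why: Chemoselective silylation with a bulky silyl chloride should take the primary C19 hydroxyl well ahead of the secondary C3 hydroxyl, and this silyl ether is chosen because it will withstand the later acidic ketal hydrolysis.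

Step 9
Reactants: 13 (4R,5S,9R,10S)-19-(tert-butyldiphenylsilyloxy)-13,13-ethylenedioxy-14,15-dinorlabd-8(17)-en-3-ol
Product: 14 O-[(4R,5S,9R,10S)-19-(tert-butyldiphenylsilyloxy)-13,13-ethylenedioxy-14,15-dinorlabd-8(17)-en-3-yl] O-phenyl thiocarbonate
Conditions: PhOC(S)Cl (1.5 equiv), pyridine, DMAP (cat.), CH2Cl2, rt
Reagents that add atoms: O-phenyl chlorothionoformate, S=C(Cl)Oc1ccccc1
Why: DMAP-catalysed acylation of the C3 alcohol gives the thionocarbonate required for radical deoxygenation, acylation of an equatorial hydroxyl next to a quaternary carbon being routine.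

Step 10
Reactants: 14 O-[(4R,5S,9R,10S)-19-(tert-butyldiphenylsilyloxy)-13,13-ethylenedioxy-14,15-dinorlabd-8(17)-en-3-yl] O-phenyl thiocarbonate
Product: 15 (4R,5S,9R,10S)-19-(tert-butyldiphenylsilyloxy)-13,13-ethylenedioxy-14,15-dinorlabd-8(17)-ene
Conditions: Bu3SnH (1.5 equiv), AIBN (0.1 equiv), toluene, 90 °C
Reagents that add atoms: none
Why: In the Barton–McCombie deoxygenation the stannyl radical adds to the thiocarbonyl, β-scission gives the secondary C3 radical and this takes hydrogen from Bu3SnH, no alkene being within reach for cyclization and no stereocentre being at risk.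

Step 11
Reactants: 15 (4R,5S,9R,10S)-19-(tert-butyldiphenylsilyloxy)-13,13-ethylenedioxy-14,15-dinorlabd-8(17)-ene
Product: 16 (4R,5S,9R,10S)-19-(tert-butyldiphenylsilyloxy)-14,15-dinorlabd-8(17)-en-13-one
Conditions: PPTS (0.2 equiv), acetone/H2O 10:1, 55 °C
Reagents that add atoms: water, O
Why: Mild acid-catalysed ketal hydrolysis should free the methyl ketone without cleaving the neopentyl tert-butyldiphenylsilyl ether or moving the exocyclic alkene into the ring.

Step 12
Reactants: 16 (4R,5S,9R,10S)-19-(tert-butyldiphenylsilyloxy)-14,15-dinorlabd-8(17)-en-13-one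
Product: 18 (4R,5S,9R,10S)-19-(tert-butyldiphenylsilyloxy)-14,15-dinorlabda-8(17),13(16)-dien-13-yl trifluoromethanesulfonate, via potassium enolate 17 (not isolated)
Conditions: KN(SiMe3)2 (1.1 equiv), THF, −78 °C; then PhNTf2 (1.1 equiv), −78 to −20 °C
Reagents that add atoms: N-phenylbis(trifluoromethanesulfonimide), O=S(=O)(N(c1ccccc1)S(=O)(=O)C(F)(F)F)C(F)(F)F
Why: Kinetic enolization with the hindered amide base at low temperature removes a proton from the C16 methyl group rather than from C12, and O-sulfonylation of the enolate (kinetic enolate trapping) fixes the terminal enol triflate.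

Step 13
Reactants: 18 (4R,5S,9R,10S)-19-(tert-butyldiphenylsilyloxy)-14,15-dinorlabda-8(17),13(16)-dien-13-yl trifluoromethanesulfonate; 19 tributyl(vinyl)stannane
Product: 20 tert-butyl{[(4R,5S,9R,10S)-labda-8(17),13(16),14-trien-19-yl]oxy}diphenylsilane
Conditions: Pd(PPh3)4 (5 mol %), LiCl (3 equiv), THF, 60 °C
Reagents that add atoms: none
Why: In the Stille coupling, oxidative addition of the alkenyl triflate to zerovalent palladium, chloride-assisted vinyl transfer from tin and reductive elimination form C13–C14 and complete the 2-substituted 1,3-diene.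

Step 14
Reactants: 20 tert-butyl{[(4R,5S,9R,10S)-labda-8(17),13(16),14-trien-19-yl]oxy}diphenylsilane
Product: 21 (4R,5S,9R,10S)-labda-8(17),13(16),14-trien-19-ol (ent-labdane series)
Conditions: TBAF (3 equiv), THF, rt to 40 °C
Reagents that add atoms: none
Why: Fluoride-mediated desilylation, driven by Si–F bond formation, should free the neopentyl C19 alcohol and leave the triene untouched.

Step 15
Reactants: 21 (4R,5S,9R,10S)-labda-8(17),13(16),14-trien-19-ol; 22 [bis(2,2,2-trifluoroethoxy)phosphoryl]acetic acid
Product: 23 (4R,5S,9R,10S)-labda-8(17),13(16),14-trien-19-yl [bis(2,2,2-trifluoroethoxy)phosphoryl]acetate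
Conditions: DCC (1.3 equiv), DMAP (0.1 equiv), CH2Cl2, 0 °C to rt
Reagents that add atoms: none
Why: Steglich esterification (carbodiimide activation with DMAP acyl transfer) acylates the hindered primary alcohol under neutral conditions at or below room temperature, which the diene tolerates.

Step 16
Reactants: 23 (4R,5S,9R,10S)-labda-8(17),13(16),14-trien-19-yl [bis(2,2,2-trifluoroethoxy)phosphoryl]acetate; 24 4-(tert-butyldimethylsilyloxy)benzaldehyde
Product: 26 (4R,5S,9R,10S)-labda-8(17),13(16),14-trien-19-yl (Z)-3-[4-(tert-butyldimethylsilyloxy)phenyl]prop-2-enoate, via potassium phosphonate carbanion 25 (not isolated)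
Conditions: KN(SiMe3)2 (1.05 equiv), 18-crown-6 (4 equiv), THF, −78 °C; then 24 (1.1 equiv), −78 °C, light excluded
Reagents that add atoms: none
Why: In the Still–Gennari variant of the Horner–Wadsworth–Emmons olefination the electron-poor phosphonate and the crown-separated potassium ion make collapse of the syn adduct faster than its equilibration, so the (Z)-cinnamate should dominate with an aromatic aldehyde.

Step 17
Reactants: 26 (4R,5S,9R,10S)-labda-8(17),13(16),14-trien-19-yl (Z)-3-[4-(tert-butyldimethylsilyloxy)phenyl]prop-2-enoate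
Product: 27 target CNP0131099.2, (4R,5S,9R,10S)-labda-8(17),13(16),14-trien-19-yl (Z)-3-(4-hydroxyphenyl)prop-2-enoate
Conditions: TBAF (1.1 equiv), AcOH (1.1 equiv), THF, 0 °C, light excluded
Reagents that add atoms: none
Why: Fluoride-mediated cleavage of the aryl silyl ether, buffered with acetic acid so that the phenoxide cannot trigger acyl transfer or Z-to-E equilibration, should release the phenol, and darkness prevents photoisomerization of the (Z)-coumarate.

**Compound list**

1 | (E)-geranylacetone, (5E)-6,10-dimethylundeca-5,9-dien-2-one | CC(=O)CC/C=C(\C)CCC=C(C)C | starting material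
2 | 2-[(3E)-4,8-dimethylnona-3,7-dien-1-yl]-2-methyl-1,3-dioxolane | CC1(CC/C=C(\C)CCC=C(C)C)OCCO1 | intermediate
3 | (2E,6E)-2,6-dimethyl-9-(2-methyl-1,3-dioxolan-2-yl)nona-2,6-dien-1-ol | CC1(CC/C=C(\C)CC/C=C(\C)CO)OCCO1 | intermediate
4 | (2E,6E)-2,6-dimethyl-9-(2-methyl-1,3-dioxolan-2-yl)nona-2,6-dien-1-yl methanesulfonate (not isolated) | CC1(CC/C=C(\C)CC/C=C(\C)COS(C)(=O)=O)OCCO1 | intermediate
5 | 2-[(3E,7E)-9-bromo-4,8-dimethylnona-3,7-dien-1-yl]-2-methyl-1,3-dioxolane | CC1(CC/C=C(\C)CC/C=C(\C)CBr)OCCO1 | intermediate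
6 | (+)-8-phenylmenthol, (1S,2R,5S)-5-methyl-2-(2-phenylpropan-2-yl)cyclohexan-1-ol | O[C@H]1C[C@@H](C)CC[C@@H]1C(C)(C)c2ccccc2 | starting material
7 | ethyl 2-methyl-3-oxobutanoate | CCOC(=O)C(C)C(C)=O | starting material
8 | (1S,2R,5S)-8-phenylmenthyl 2-methyl-3-oxobutanoate (C2 epimers) | CC(=O)C(C)C(=O)O[C@H]1C[C@@H](C)CC[C@@H]1C(C)(C)c2ccccc2 | intermediate
9 | sodium lithium dienolate (dianion) of 8 (not isolated) | [Na+].[Li+].C=C([O-])C(C)=C([O-])O[C@H]1C[C@@H](C)CC[C@@H]1C(C)(C)c2ccccc2 | intermediate
10 | (1S,2R,5S)-8-phenylmenthyl (6E,10E)-2,6,10-trimethyl-13-(2-methyl-1,3-dioxolan-2-yl)-3-oxotrideca-6,10-dienoate (C2 epimers) | CC1(CC/C=C(\C)CC/C=C(\C)CCC(=O)C(C)C(=O)O[C@H]2C[C@@H](C)CC[C@@H]2C(C)(C)c3ccccc3)OCCO1 | intermediate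
11 | (1S,2R,5S)-8-phenylmenthyl (4S,5S,9R,10S)-13,13-ethylenedioxy-3-oxo-14,15-dinorlabd-8(17)-en-19-oate (ester axial and cis to C20, trans ring fusion, C11 equatorial) | CC3(CC[C@@H]1C(=C)CC[C@@H]2[C@](C)(C(=O)O[C@H]4C[C@@H](C)CC[C@@H]4C(C)(C)c5ccccc5)C(=O)CC[C@@]12C)OCCO3 | intermediate
12 | (4R,5S,9R,10S)-13,13-ethylenedioxy-14,15-dinorlabd-8(17)-ene-3,19-diol (C3 configuration left open, equatorial alcohol expected) | CC3(CC[C@@H]1C(=C)CC[C@@H]2[C@](C)(CO)C(O)CC[C@@]12C)OCCO3 | intermediate
13 | (4R,5S,9R,10S)-19-(tert-butyldiphenylsilyloxy)-13,13-ethylenedioxy-14,15-dinorlabd-8(17)-en-3-ol | CC3(CC[C@@H]1C(=C)CC[C@@H]2[C@](C)(CO[Si](c4ccccc4)(c5ccccc5)C(C)(C)C)C(O)CC[C@@]12C)OCCO3 | intermediate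
14 | O-phenyl thiocarbonate of 13 at O3 | CC3(CC[C@@H]1C(=C)CC[C@@H]2[C@](C)(CO[Si](c4ccccc4)(c5ccccc5)C(C)(C)C)C(OC(=S)Oc6ccccc6)CC[C@@]12C)OCCO3 | intermediate
15 | (4R,5S,9R,10S)-19-(tert-butyldiphenylsilyloxy)-13,13-ethylenedioxy-14,15-dinorlabd-8(17)-ene | CC3(CC[C@@H]1C(=C)CC[C@@H]2[C@](C)(CO[Si](c4ccccc4)(c5ccccc5)C(C)(C)C)CCC[C@@]12C)OCCO3 | intermediate
16 | (4R,5S,9R,10S)-19-(tert-butyldiphenylsilyloxy)-14,15-dinorlabd-8(17)-en-13-one | CC(=O)CC[C@@H]1C(=C)CC[C@@H]2[C@](C)(CO[Si](c3ccccc3)(c4ccccc4)C(C)(C)C)CCC[C@@]12C | intermediate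
17 | potassium enolate of 16 at C13–C16 (not isolated) | [K+].C=C([O-])CC[C@@H]1C(=C)CC[C@@H]2[C@](C)(CO[Si](c3ccccc3)(c4ccccc4)C(C)(C)C)CCC[C@@]12C | intermediate
18 | (4R,5S,9R,10S)-19-(tert-butyldiphenylsilyloxy)-14,15-dinorlabda-8(17),13(16)-dien-13-yl trifluoromethanesulfonate | C=C(OS(=O)(=O)C(F)(F)F)CC[C@@H]1C(=C)CC[C@@H]2[C@](C)(CO[Si](c3ccccc3)(c4ccccc4)C(C)(C)C)CCC[C@@]12C | intermediate
19 | tributyl(vinyl)stannane | C=C[Sn](CCCC)(CCCC)CCCC | starting material
20 | tert-butyl{[(4R,5S,9R,10S)-labda-8(17),13(16),14-trien-19-yl]oxy}diphenylsilane | C=CC(=C)CC[C@@H]1C(=C)CC[C@@H]2[C@](C)(CO[Si](c3ccccc3)(c4ccccc4)C(C)(C)C)CCC[C@@]12C | intermediate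
21 | (4R,5S,9R,10S)-labda-8(17),13(16),14-trien-19-ol (ent-labdane series) | C=CC(=C)CC[C@@H]1C(=C)CC[C@@H]2[C@](C)(CO)CCC[C@@]12C | intermediate
22 | [bis(2,2,2-trifluoroethoxy)phosphoryl]acetic acid | OC(=O)CP(=O)(OCC(F)(F)F)OCC(F)(F)F | starting material
23 | (4R,5S,9R,10S)-labda-8(17),13(16),14-trien-19-yl [bis(2,2,2-trifluoroethoxy)phosphoryl]acetate | C=CC(=C)CC[C@@H]1C(=C)CC[C@@H]2[C@](C)(COC(=O)CP(=O)(OCC(F)(F)F)OCC(F)(F)F)CCC[C@@]12C | intermediate
24 | 4-(tert-butyldimethylsilyloxy)benzaldehyde | O=Cc1ccc(O[Si](C)(C)C(C)(C)C)cc1 | starting material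
25 | potassium carbanion of phosphonoacetate 23 (not isolated) | [K+].C=CC(=C)CC[C@@H]1C(=C)CC[C@@H]2[C@](C)(COC(=O)[CH-]P(=O)(OCC(F)(F)F)OCC(F)(F)F)CCC[C@@]12C | intermediate
26 | (4R,5S,9R,10S)-labda-8(17),13(16),14-trien-19-yl (Z)-3-[4-(tert-butyldimethylsilyloxy)phenyl]prop-2-enoate | C=CC(=C)CC[C@@H]1C(=C)CC[C@@H]2[C@](C)(COC(=O)/C=C\c3ccc(O[Si](C)(C)C(C)(C)C)cc3)CCC[C@@]12C | intermediate
27 | target CNP0131099.2, (4R,5S,9R,10S)-labda-8(17),13(16),14-trien-19-yl (Z)-3-(4-hydroxyphenyl)prop-2-enoate | C=CC(=C)CC[C@@H]1C(=C)CC[C@@H]2[C@](C)(COC(=O)/C=C\c3ccc(O)cc3)CCC[C@@]12C | target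

**Step count**

Total: 17 steps. Longest linear sequence: 16 steps (from 1 through steps 1–3 and 5–17 to 27); the auxiliary branch (step 4) joins at step 5.

**Steps most likely to fail**

Step 6. The open, non-chelated C4 radical may be attacked on both faces with little discrimination by the auxiliary, so that the four ring stereocentres form without adequate absolute control; slow opening of the ketal in acetic acid would add to the loss. The fallback replaces dipole control by chelate control and sets out from bromide 5. (1R,2S,5R)-8-Phenylmenthol is acetoacetylated with 2,2,6-trimethyl-4H-1,3-dioxin-4-one (xylene, 140 °C) to give (1R,2S,5R)-8-phenylmenthyl acetoacetate F1. Its dianion (NaH, then n-BuLi, THF, 0 °C) is alkylated with 5 to the C4-unsubstituted dienyl keto ester F2. F2 is cyclized with Mn(OAc)3/Cu(OAc)2 in the presence of Yb(OTf)3 in CF3CH2OH at −5 °C. The ytterbium chelate holds the two carbonyl groups syn, so the face is chosen within a rigid ring; this is expected to invert the sense of shielding, hence the antipodal auxiliary. The product is the bicyclic β-keto ester F3. C-Methylation of F3 (K2CO3, MeI, acetone) from the face opposite the axial C20 methyl group should place C18 equatorial and the ester axial, giving the C4-methylated keto ester F4. Should the Lewis acid have opened the dioxolane, it is closed again on F4 with ethylene glycol/PPTS, the C3 ketone being shielded by quaternary C4. LiAlH4 reduction of F4 (THF, reflux) returns the route at diol 12.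

Step 12. Enolization may be incompletely regioselective (deprotonation at C12 competing with the methyl group), or the enolate may equilibrate before sulfonylation; either would give internal enol triflates and, after coupling, isomeric dienes that are hard to remove. The fallback is a Shapiro route and sets out from methyl ketone 16. Condensation with 2,4,6-triisopropylbenzenesulfonyl hydrazide (THF, rt) gives the 2,4,6-triisopropylbenzenesulfonyl hydrazone F5. Treatment with n-BuLi (2.2 equiv, THF, −78 to 0 °C) forms the dianion at the methyl group, and loss of sulfinate and nitrogen leaves the 13-lithio-13(16)-alkene. This is quenched with I2 at −78 °C to give the 13-iodo-13(16)-alkene F6. Stille coupling of F6 with 19 (Pd(PPh3)4, DMF, 40 °C) returns the route at triene 20.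

Step 16. The kinetic preference for the Z-alkene may be eroded with the electron-rich aromatic aldehyde, or the cinnamate may equilibrate towards the E-isomer in the basic medium, which would deliver the E-coumarate. The fallback sets the geometry in the coupling partner and sets out from alcohol 21. Steglich esterification with (Z)-3-iodoacrylic acid (DCC, DMAP cat., CH2Cl2, −20 to 0 °C) gives the (Z)-3-iodoacrylate F7. Suzuki–Miyaura coupling of F7 with 4-hydroxyphenylboronic acid (Pd(PPh3)4, K3PO4, THF/H2O, rt, light excluded) proceeds with retention of alkene geometry. It returns the route directly at target 27, so that 23 to 26 and the phenol protection are bypassed.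

**Further compounds**

F1 | step 6 | (1R,2S,5R)-8-phenylmenthyl acetoacetate | CC(=O)CC(=O)O[C@@H]1C[C@H](C)CC[C@H]1C(C)(C)c2ccccc2
F2 | step 6 | (1R,2S,5R)-8-phenylmenthyl (6E,10E)-6,10-dimethyl-13-(2-methyl-1,3-dioxolan-2-yl)-3-oxotrideca-6,10-dienoate | CC1(CC/C=C(\C)CC/C=C(\C)CCC(=O)CC(=O)O[C@@H]2C[C@H](C)CC[C@H]2C(C)(C)c3ccccc3)OCCO1
F3 | step 6 | (1R,2S,5R)-8-phenylmenthyl (5R,9R,10R)-13,13-ethylenedioxy-3-oxo-14,15,18-trinorlabd-8(17)-en-19-oate (C4 epimerizable) | CC3(CC[C@@H]1C(=C)CC[C@@H]2C(C(=O)O[C@@H]4C[C@H](C)CC[C@H]4C(C)(C)c5ccccc5)C(=O)CC[C@@]12C)OCCO3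
F4 | step 6 | (1R,2S,5R)-8-phenylmenthyl (4S,5S,9R,10S)-13,13-ethylenedioxy-3-oxo-14,15-dinorlabd-8(17)-en-19-oate | CC3(CC[C@@H]1C(=C)CC[C@@H]2[C@](C)(C(=O)O[C@@H]4C[C@H](C)CC[C@H]4C(C)(C)c5ccccc5)C(=O)CC[C@@]12C)OCCO3
F5 | step 12 | 2,4,6-triisopropylbenzenesulfonyl hydrazone of ketone 16 | CC(=NNS(=O)(=O)c1c(C(C)C)cc(C(C)C)cc1C(C)C)CC[C@@H]2C(=C)CC[C@@H]3[C@](C)(CO[Si](c4ccccc4)(c5ccccc5)C(C)(C)C)CCC[C@@]23C
F6 | step 12 | tert-butyl{[(4R,5S,9R,10S)-13-iodo-14,15-dinorlabda-8(17),13(16)-dien-19-yl]oxy}diphenylsilane | C=C(I)CC[C@@H]1C(=C)CC[C@@H]2[C@](C)(CO[Si](c3ccccc3)(c4ccccc4)C(C)(C)C)CCC[C@@]12C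
F7 | step 16 | (4R,5S,9R,10S)-labda-8(17),13(16),14-trien-19-yl (Z)-3-iodoprop-2-enoate | C=CC(=C)CC[C@@H]1C(=C)CC[C@@H]2[C@](C)(COC(=O)/C=C\I)CCC[C@@]12C
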